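A direct plan would follow the biogenesis of the ent-labdane core: geranylgeranyl diphosphate A1 would be bicyclised by a class 2 diterpene cyclase to ent-copalyl diphosphate A2 and dephosphorylated to ent-copalol A3.
Hydrogenation of the 13,14-olefin and oxidation of C15 would give acid A4, acid would move the 8(17)-olefin into ring B (A5), and A5 would be esterified with the protected glycerol A6 and deprotected.
Its weakest steps would be:
- the enzymatic bicyclisation, which would need a diphosphate made in extra steps, a recombinant protein and micromolar substrate;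
- the hydrogenation that would set C13 by catalyst control on the valuable bicycle, where an error would give a hardly separable epimer;
- the acid-catalysed olefin migration, an equilibration that could stop at a mixture of 7-, 8- and 8(17)-enes.

The route rests on annulating ring A onto (S)-carvone, whose ten carbons are ring B (C5–C10), C17 and the C4 isopropyl unit, with the enone marking C8=C9. C5 is bought and C10 is relayed from it by two enolate alkylations. The key step, a hydrogen-atom-transfer-initiated 6-endo radical cyclization, converts the isopropenyl carbon into the gem-dimethyl quaternary C4, forms C3–C4 and closes ring A as a trans-decalin in one operation. Reduction of the enone then gives the C8–C9 enolate regiospecifically, and its triflate is coupled at C9–C11 with a chain that already holds C13 and the glycerol diester. Cyclase, diphosphate, olefin migration and late hydrogenation thus disappear.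

Key step: step 3

Remark: positions in the bicyclic compounds are given in labdane numbering (ring A = C1–C5 and C10, ring B = C5–C10, C17 on C8, C18 and C19 on C4, C20 on C10).
Assumption: the minor C10 epimer formed in step 2 is removed by chromatography at 6 or 7.

Step 1
Reactants: 1 (S)-(+)-carvone
Product: 3 (5S)-2,6-dimethyl-5-(prop-1-en-2-yl)cyclohex-2-en-1-one (6-methylcarvone; both C6 epimers), via lithium dienolate 2 (not isolated)
Conditions: LiN(iPr)2 (1.05 equiv), THF, −78 °C; MeI (1.5 equiv), −78 → −20 °C
Reagents that add atoms: iodomethane, CI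
Why: Enolate alkylation: kinetic deprotonation at the α′ carbon (carvone C6, the future C10) and SN2 methylation of the cross-conjugated dienolate bring in C20; the new center forms as a mixture, which does not matter because it becomes trigonal again in step 2, and C5 is not touched.

Step 2
Reactants: 3 6-methylcarvone; 4 2,3-bis(phenylsulfonyl)prop-1-ene
Product: 6 (5R,6R)-2,6-dimethyl-6-[2-(phenylsulfonyl)prop-2-en-1-yl]-5-(prop-1-en-2-yl)cyclohex-2-en-1-one, via lithium dienolate 5 (not isolated)
Conditions: LiN(iPr)2 (1.1 equiv), THF/DMPU, −78 °C; 4 (1.2 equiv), −78 → −40 °C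
Reagents that add atoms: none
Why: Enolate alkylation by conjugate addition–elimination (SN2′) on the allylic vinyl sulfone 4 with loss of benzenesulfinate: the dienolate should be attacked on the face anti to the C5 isopropenyl group, so that the new CH2 (C1) stands trans to C4 and the methyl (C20) cis, which sets the quaternary C10 by substrate control from the purchased C5.

Step 3
Reactants: 6 (5R,6R)-2,6-dimethyl-6-[2-(phenylsulfonyl)prop-2-en-1-yl]-5-(prop-1-en-2-yl)cyclohex-2-en-1-one
Product: 7 (4aR,8aR)-2,5,5,8a-tetramethyl-7-(phenylsulfonyl)-4a,5,6,7,8,8a-hexahydronaphthalen-1(4H)-one (C7 epimers; C7 = labdane C2)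
Conditions: Fe(acac)3 (0.3 equiv), PhSiH3 (2.5 equiv), EtOH/(CH2OH)2 5:1, 60 °C, 0.02 M, argon
Reagents that add atoms: none
Why: The iron hydride formed from Fe(acac)3 and PhSiH3 in ethanol transfers a hydrogen atom to the CH2 terminus of the electron-rich isopropenyl group, the tertiary C4 radical adds to the unsubstituted terminus (C3) of the 2-sulfonylallyl arm, and the α-sulfonyl C2 radical is reduced by divalent iron and protonated by the solvent. The closest known reaction type is the iron-mediated reductive olefin coupling (hydrogen-atom-transfer-initiated Giese addition) in its intramolecular form. Ring A is closed in the 6-endo-trig mode, because the 5-exo alternative would place the radical against the polarity of the acceptor on the sulfonyl-bearing carbon and would give a strained trans-fused five-membered ring. No stereocenter of the target is made here: C4 receives its two methyl groups (one is the former =CH2), the C2 epimers converge when the sulfonyl group is removed in step 4, and the trans ring fusion follows from the trans C5/C10 substituents of 6, which close through a chair with both new ring bonds equatorial on ring B. The step needs selective hydrogen-atom transfer among three olefins and ring closure before the C4 radical is reduced; the enone and the vinyl sulfone are electron-poor and should accept hydrogen atoms slowly, and the acceptor terminus sits five atoms from the radical, so closure should outrun bimolecular reduction at this dilution.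

Step 4
Reactants: 7 (4aR,8aR)-2,5,5,8a-tetramethyl-7-(phenylsulfonyl)-4a,5,6,7,8,8a-hexahydronaphthalen-1(4H)-one
Product: 9 (4aR,8aR)-2,5,5,8a-tetramethyl-3,4,4a,5,6,7,8,8a-octahydronaphthalen-1-yl trifluoromethanesulfonate, via lithium enolate 8 (not isolated)
Conditions: Li (6 equiv), NH3(l)/THF, t-BuOH (2 equiv), −78 °C; isoprene; NH3 evaporated; then PhNTf2 (3 equiv), THF, −78 → 0 °C
Reagents that add atoms: N-phenylbis(trifluoromethanesulfonimide), O=S(=O)(N(c1ccccc1)S(=O)(=O)C(F)(F)F)C(F)(F)F
Why: Dissolving-metal (Birch-type) reduction with enolate trapping: two electrons and one proton turn the enone into the C8–C9 lithium enolate, the only enolate possible next to the quaternary C10, two more electrons cleave the C2–S bond (reductive desulfonylation), and O-sulfonylation by PhNTf2 fixes the future C8=C9 olefin; C5 and C10 cannot epimerise.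

Step 5
Reactants: 10 methyl hydrogen (R)-3-methylglutarate
Product: 12 (4R)-4-methyloxan-2-one, via hydroxy ester 11 (not isolated)
Conditions: BH3·SMe2 (1.1 equiv), THF, −15 → 20 °C; MeOH; then TsOH (5 mol%), toluene, 80 °C
Reagents that add atoms: none
Why: Chemoselective borane reduction of the free carboxylic acid beside the methyl ester, then acid-catalysed lactonisation with loss of methanol; the purchased stereocenter (future C13) is not involved, the reduced carbon becomes C11 and the ester carbon C15.

Step 6
Reactants: 12 (4R)-4-methyloxan-2-one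
Product: 14 (3S)-5-iodo-3-methylpentanoic acid, via trimethylsilyl ester 13 (not isolated)
Conditions: NaI (1.5 equiv), Me3SiCl (1.5 equiv), MeCN, 60 °C; then H2O
Reagents that add atoms: sodium iodide, [Na+].[I-]
Why: Lactone cleavage with iodotrimethylsilane made in the flask: silicon activates the carbonyl oxygen, iodide opens the ring by SN2 at the O–CH2 carbon, and water hydrolyses the silyl ester on work-up; the stereocenter keeps its arrangement (the descriptor becomes S only because CH2CH2I outranks CH2CO2H).

Step 7
Reactants: 15 (S)-glycidol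
Product: 16 (2R)-2-{[(4-methoxyphenyl)methoxy]methyl}oxirane
Conditions: NaH (1.1 equiv), 4-MeOC6H4CH2Cl (1.05 equiv), Bu4NI (5 mol%), THF/DMF, 0 °C → rt
Reagents that add atoms: 4-methoxybenzyl chloride, COc1ccc(CCl)cc1
Why: Williamson ether synthesis on the primary hydroxyl; C2 is not a reacting center (the descriptor changes from S to R only because the ether CH2 outranks the ring CH2).

Step 8
Reactants: 16 (2R)-2-{[(4-methoxyphenyl)methoxy]methyl}oxirane
Product: 17 (2S)-2-hydroxy-3-[(4-methoxyphenyl)methoxy]propyl acetate
Conditions: AcOH (1.5 equiv), Bu4NOAc (10 mol%), toluene, 80 °C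
Reagents that add atoms: acetic acid, CC(=O)O
Why: Carboxylate-catalysed SN2 opening of the terminal epoxide by acetic acid at the unsubstituted CH2, which leaves C2 untouched and frees only the secondary hydroxyl.

Step 9
Reactants: 14 (3S)-5-iodo-3-methylpentanoic acid; 17 (2S)-2-hydroxy-3-[(4-methoxyphenyl)methoxy]propyl acetate
Product: 18 (2S)-1-(acetyloxy)-3-[(4-methoxyphenyl)methoxy]propan-2-yl (3S)-5-iodo-3-methylpentanoate
Conditions: EDC·HCl (1.3 equiv), DMAP (0.1 equiv), CH2Cl2, 0 °C
Reagents that add atoms: none
Why: Steglich-type esterification (carbodiimide activation, DMAP acyl transfer) of the secondary hydroxyl, run cold so that the primary acetate should not migrate and the iodo acid should not lactonise; no stereocenter is involved.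

Step 10
Reactants: 18 (2S)-1-(acetyloxy)-3-[(4-methoxyphenyl)methoxy]propan-2-yl (3S)-5-iodo-3-methylpentanoate; 9 (4aR,8aR)-2,5,5,8a-tetramethyl-3,4,4a,5,6,7,8,8a-octahydronaphthalen-1-yl trifluoromethanesulfonate
Product: 20 (2S)-1-(acetyloxy)-3-[(4-methoxyphenyl)methoxy]propan-2-yl (5R,10R,13R)-labd-8-en-15-oate, via alkylzinc iodide 19 (not isolated)
Conditions: 18 (1.5 equiv), Zn dust (activated with BrCH2CH2Br and Me3SiCl), LiCl, THF, 40 °C; then 9, PdCl2(dppf) (5 mol%), THF/NMP 2:1, 60 °C
Reagents that add atoms: none
Why: Negishi sp3–sp2 cross-coupling: zinc inserts into the primary C–I bond without touching the two ester groups, and zerovalent palladium with the wide-bite-angle ligand dppf joins C11 to C9 (oxidative addition, transmetalation, reductive elimination), so that the tetrasubstituted C8=C9 olefin forms exactly where the triflate stood and C13 arrives with the chain.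

Step 11
Reactants: 20 (2S)-1-(acetyloxy)-3-[(4-methoxyphenyl)methoxy]propan-2-yl (5R,10R,13R)-labd-8-en-15-oate
Product: 21 (2S)-1-(acetyloxy)-3-hydroxypropan-2-yl (5R,10R,13R)-labd-8-en-15-oate (target)
Conditions: DDQ (1.3 equiv), CH2Cl2/pH 7 phosphate buffer 10:1, 0 °C; short column on boric-acid-treated SiO2, stored cold
Reagents that add atoms: none
Why: Oxidative cleavage of the 4-methoxybenzyl ether by DDQ (hydride abstraction, hydrolysis of the oxocarbenium ion) under buffered neutral conditions, chosen so that the sn-2 ester should not migrate to the freed primary hydroxyl and the tetrasubstituted olefin is left alone.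

**Compound list**

1 | (S)-(+)-carvone, (5S)-2-methyl-5-(prop-1-en-2-yl)cyclohex-2-en-1-one | CC(=C)[C@H]1CC=C(C)C(=O)C1 | starting material
2 | lithium (3S)-6-methyl-3-(prop-1-en-2-yl)cyclohexa-1,5-dien-1-olate | [Li+].[O-]C1=C[C@@H](C(C)=C)CC=C1C | intermediate (not isolated)
3 | (5S)-2,6-dimethyl-5-(prop-1-en-2-yl)cyclohex-2-en-1-one (C6 epimers) | O=C1C(C)=CC[C@H](C(C)=C)C1C | intermediate
4 | 2,3-bis(phenylsulfonyl)prop-1-ene | C=C(CS(=O)(=O)c1ccccc1)S(=O)(=O)c1ccccc1 | starting material
5 | lithium (3R)-2,6-dimethyl-3-(prop-1-en-2-yl)cyclohexa-1,5-dien-1-olate | [Li+].[O-]C1=C(C)[C@@H](C(C)=C)CC=C1C | intermediate (not isolated)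
6 | (5R,6R)-2,6-dimethyl-6-[2-(phenylsulfonyl)prop-2-en-1-yl]-5-(prop-1-en-2-yl)cyclohex-2-en-1-one | O=C1C(C)=CC[C@H](C(C)=C)[C@@]1(C)CC(=C)S(=O)(=O)c1ccccc1 | intermediate
7 | (4aR,8aR)-2,5,5,8a-tetramethyl-7-(phenylsulfonyl)-4a,5,6,7,8,8a-hexahydronaphthalen-1(4H)-one (C7 epimers) | O=C1C(C)=CC[C@@H]2C(C)(C)CC(S(=O)(=O)c3ccccc3)C[C@@]12C | intermediate
8 | lithium (4aR,8aR)-2,5,5,8a-tetramethyl-3,4,4a,5,6,7,8,8a-octahydronaphthalen-1-olate | [Li+].[O-]C1=C(C)CC[C@@H]2C(C)(C)CCC[C@@]12C | intermediate (not isolated)
9 | (4aR,8aR)-2,5,5,8a-tetramethyl-3,4,4a,5,6,7,8,8a-octahydronaphthalen-1-yl trifluoromethanesulfonate | O=S(=O)(OC1=C(C)CC[C@@H]2C(C)(C)CCC[C@@]12C)C(F)(F)F | intermediate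
10 | methyl hydrogen (R)-3-methylglutarate, (3R)-5-methoxy-3-methyl-5-oxopentanoic acid | COC(=O)C[C@H](C)CC(=O)O | starting material
11 | methyl (3R)-5-hydroxy-3-methylpentanoate | COC(=O)C[C@H](C)CCO | intermediate (not isolated)
12 | (4R)-4-methyloxan-2-one | O=C1C[C@H](C)CCO1 | intermediate
13 | trimethylsilyl (3S)-5-iodo-3-methylpentanoate | C[Si](C)(C)OC(=O)C[C@H](C)CCI | intermediate (not isolated)
14 | (3S)-5-iodo-3-methylpentanoic acid | OC(=O)C[C@H](C)CCI | intermediate
15 | (S)-glycidol, [(2S)-oxiran-2-yl]methanol | C1[C@H](CO)O1 | starting material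
16 | (2R)-2-{[(4-methoxyphenyl)methoxy]methyl}oxirane | C1[C@H](COCc2ccc(OC)cc2)O1 | intermediate
17 | (2S)-2-hydroxy-3-[(4-methoxyphenyl)methoxy]propyl acetate | CC(=O)OC[C@H](COCc1ccc(OC)cc1)O | intermediate
18 | (2S)-1-(acetyloxy)-3-[(4-methoxyphenyl)methoxy]propan-2-yl (3S)-5-iodo-3-methylpentanoate | CC(=O)OC[C@H](COCc1ccc(OC)cc1)OC(=O)C[C@H](C)CCI | intermediate
19 | {(3S)-5-{[(2S)-1-(acetyloxy)-3-[(4-methoxyphenyl)methoxy]propan-2-yl]oxy}-3-methyl-5-oxopentyl}(iodo)zinc | CC(=O)OC[C@H](COCc1ccc(OC)cc1)OC(=O)C[C@H](C)CC[Zn]I | intermediate (not isolated)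
20 | (2S)-1-(acetyloxy)-3-[(4-methoxyphenyl)methoxy]propan-2-yl (5R,10R,13R)-labd-8-en-15-oate | CC(=O)OC[C@H](COCc1ccc(OC)cc1)OC(=O)C[C@H](C)CCC1=C(C)CC[C@@H]2C(C)(C)CCC[C@@]12C | intermediate
21 | (2S)-1-(acetyloxy)-3-hydroxypropan-2-yl (5R,10R,13R)-labd-8-en-15-oate | CC(=O)OC[C@H](CO)OC(=O)C[C@H](C)CCC1=C(C)CC[C@@H]2C(C)(C)CCC[C@@]12C | target

Total step count: 11.
Longest linear sequence: 6 steps (steps 1, 2, 3, 4, 10 and 11, from (S)-carvone).

Steps most likely to fail:

1. Step 3 (radical ring closure). The C4 radical could be reduced before it cyclises, or the hydride could attack the enone. Fallback: from 6, Markovnikov addition of HBr (HBr/AcOH, CH2Cl2, −20 °C) to the isopropenyl group would give the tertiary bromide (5S,6R)-5-(2-bromopropan-2-yl)-2,6-dimethyl-6-[2-(phenylsulfonyl)prop-2-en-1-yl]cyclohex-2-en-1-one F1. A tin hydride chain (Bu3SnH by syringe pump, AIBN, benzene, 80 °C) would then make the same C4 radical by bromine abstraction, with no metal hydride present, and the 6-endo closure would rejoin the route at 7.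

2. Step 10 (sp3–sp2 coupling). Transmetalation at the hindered triflate could be slow, and β-hydride elimination from the alkylpalladium could give the reduced olefin instead. Fallback: from 18, dehydroiodination (DBU, toluene, 80 °C) would give the terminal olefin (2S)-1-(acetyloxy)-3-[(4-methoxyphenyl)methoxy]propan-2-yl (3S)-3-methylpent-4-enoate F2. Hydroboration with 9-BBN (THF, rt) would give the B-alkyl-9-borabicyclononane F3. A B-alkyl Suzuki–Miyaura coupling of F3 with 9 (PdCl2(dppf), AsPh3, aqueous K3PO4, DMF/THF, rt) would transfer the chain from a borate instead of an organozinc and return to 20.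

3. Step 4 (one-pot reduction and triflation). C–S cleavage could be incomplete, or the enolate could be lost to the basic by-products before O-sulfonylation. Fallback: from 7, the same Li/NH3 reduction quenched with NH4Cl would give the saturated, sulfur-free ketone (4aR,8aR)-2,5,5,8a-tetramethyloctahydronaphthalen-1(2H)-one F4. LiN(SiMe3)2 (THF, 0 °C) would regenerate enolate 8 by deprotonation at C8, the only enolisable position, and N-(5-chloropyridin-2-yl)bis(trifluoromethanesulfonimide) would give 9.

**Further compounds**

F1 | step 3 | (5S,6R)-5-(2-bromopropan-2-yl)-2,6-dimethyl-6-[2-(phenylsulfonyl)prop-2-en-1-yl]cyclohex-2-en-1-one | O=C1C(C)=CC[C@H](C(C)(C)Br)[C@@]1(C)CC(=C)S(=O)(=O)c1ccccc1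
F2 | step 10 | (2S)-1-(acetyloxy)-3-[(4-methoxyphenyl)methoxy]propan-2-yl (3S)-3-methylpent-4-enoate | CC(=O)OC[C@H](COCc1ccc(OC)cc1)OC(=O)C[C@H](C)C=C
F3 | step 10 | (2S)-1-(acetyloxy)-3-[(4-methoxyphenyl)methoxy]propan-2-yl (3R)-5-(9-borabicyclo[3.3.1]nonan-9-yl)-3-methylpentanoate | CC(=O)OC[C@H](COCc1ccc(OC)cc1)OC(=O)C[C@H](C)CCB1C2CCCC1CCC2
F4 | step 4 | (4aR,8aR)-2,5,5,8a-tetramethyloctahydronaphthalen-1(2H)-one (C2 epimers) | O=C1C(C)CC[C@@H]2C(C)(C)CCC[C@@]12C
A1 | direct plan | (2E,6E,10E)-geranylgeranyl diphosphate | CC(C)=CCC/C(C)=C/CC/C(C)=C/CC/C(C)=C/COP(=O)(O)OP(=O)(O)O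
A2 | direct plan | ent-copalyl diphosphate | C/C(=C\COP(=O)(O)OP(=O)(O)O)CC[C@@H]1C(=C)CC[C@@H]2C(C)(C)CCC[C@@]12C
A3 | direct plan | ent-copalol | C/C(=C\CO)CC[C@@H]1C(=C)CC[C@@H]2C(C)(C)CCC[C@@]12C
A4 | direct plan | (5R,9R,10R,13R)-labd-8(17)-en-15-oic acid | OC(=O)C[C@H](C)CC[C@@H]1C(=C)CC[C@@H]2C(C)(C)CCC[C@@]12C
A5 | direct plan | (5R,10R,13R)-labd-8-en-15-oic acid | OC(=O)C[C@H](C)CCC1=C(C)CC[C@@H]2C(C)(C)CCC[C@@]12C
A6 | direct plan | (2S)-3-(benzyloxy)-2-hydroxypropyl acetate | CC(=O)OC[C@H](COCc1ccccc1)O
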